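## Analysis of the target

Daucane numbering is used throughout, and β denotes the face of the angular methyl C15.

- Target 30 is a daucane ester built on a trans-fused bicyclo[5.3.0]decane. The cyclopentane (C1–C5) carries the angular methyl at C1 and an isopropyl carbinol at C4. The cycloheptane (C1, C5–C10) carries a 3-methylbutanoate at C6, a spiro-epoxide at C8 (C14 is its methylene) and a diol at C9/C10.
- It has seven stereocentres, (1S,4R,5S,6S,8S,9S,10S). The 4-OH is β like C15, while H5, the C6 acyloxy group, the epoxide oxygen, 9-OH and 10-OH are all α.
- It follows that the ring fusion is trans, H5 and H6 are anti, and the three oxygens at C8–C10 are mutually cis and lie opposite the angular methyl.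
- The sensitive groups are the spiro-epoxide next to a free cis-diol (opened by acid, migrates under base), the tertiary alcohol (dehydration) and the ester (hydrolysis, acyl migration).
- The difficulty lies in two fully substituted carbons in the five-membered ring (C1, C4), a trans fusion that is probably not the thermodynamically favoured one at the ketone stage, and three contiguous oxygenated carbons on a flexible seven-membered ring.
- The strategy rests on one feature: in the seven-membered ring the sp3 carbon C1 sits between C5–C6 and C10–C9, and all four of these carbons later carry oxygen or hydrogen that can come from an alkene. The ring is therefore a cyclohepta-1,4-diene in disguise (C5=C6 and C9=C10 around C1). Its bonds C1–C5 and C7–C8 can be made from a three-carbon vinylcarbenoid (C5–C6–C7) and a diene (C1=C10–C9=C8).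

## Retrosynthetic reasoning

**Epoxide (C8–O, C14–O).** The epoxide of 30 is the most fragile group and is removed first, back to the exocyclic alkene of triol ester 29. The free 9α-hydroxyl of 29 is allylic to C8=C14, so a hydroxyl-directed, vanadium-catalysed epoxidation can deliver oxygen to the α face as the last step. No acid or base then follows epoxide formation.

**Ester and protecting groups (C6–O acyl).** The diol of 29 is masked as the acetonide in 28. In that form only the secondary C6 hydroxyl and the unreactive tertiary C4 hydroxyl are free, so the ester bond of 28 is cut to diol 26 and acid chloride 27. Diol 26 comes from silyl ether 25. The silyl group is needed earlier because the C6 oxygen must not be lost by elimination when C4 is still a ketone.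

**C8=C14 and the C8–C10 oxygens.** The exocyclic methylene of 25 is cut to ketone 24 (carbonyl methylenation under non-basic conditions). The two C–O bonds at C9 and C10 of 24 are cut together via diol 23 back to enone 22, since a syn-dihydroxylation gives the cis-diol in one step, on the face away from the axial C15 methyl on the adjacent carbon. The C8 carbonyl of 22 goes back to the C8 methylene of alkene 21. C8 is the only allylic position of C9=C10 that bears hydrogen, because C1 is quaternary.

**C4–isopropyl bond.** Tertiary alcohol 21 is cut at C4–C11 to ketone 19 and the Grignard reagent 20, used as its cerium derivative. The forward addition has to beat enolisation of a hindered β-silyloxy ketone and has to come from the α face.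

**C6–O and C5–H.** Silyl ether 19 comes from β-hydroxy ketone 18. The C6–O and C5–H bonds of 18 are cut to the enone of dienone 16: a copper-catalysed conjugate borylation places boron at C6, protonation of the enolate gives H5, and oxidation turns C–B into C–O with retention. This is done before any work on C8–C10 because it removes the enone, and with it the second allylic methylene (C7), which would otherwise compete in the later allylic oxidation.

**Key disconnection (C7–C8 and C1–C5).** Dienone 16 is the cyclohepta-1,4-diene named above. A retro-Cope step gives the cis-divinylcyclopropane 15 (re-forming C5–C10, cutting C7–C8). Retro-cyclopropanation of 15 (cutting C5–C1 and C5–C10) gives the open-chain vinyl diazoketone 14. Both rings and the quaternary centre are thus traced to an achiral chain. The forward reaction has to make the carbenoid choose one face of the C1=C10 alkene and place the two vinyl groups cis.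

**Vinyl diazoketone.** The vinyl group on the diazo carbon of 14 is taken back to the β-hydroxy diazoketone 13, and this by an aldol-type cut to the terminal diazoketone 11 and acetaldehyde 12. Diazoketone 11 comes from acid 9 by one-carbon homologation at the carboxyl carbon, via mixed anhydride 10.

**Dienyl chain.** Acid 9 is cut at C2–C3 (daucane numbering) to malonate 6 and dienyl bromide 5, via 7 and 8. Bromide 5 comes from alcohol 4 and ester 3, and 3 from acrolein 1 and the stabilised ylide 2. This Wittig reaction fixes the E geometry on which the cis arrangement of the vinyl groups in 15 depends.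

## Alternatives that were turned down

**Alternative 1:** The seven-membered ring is cut at C7–C8 and closed last by an intramolecular Lewis-acid-mediated Mukaiyama aldol. The silyl enol ether of a C6 methyl ketone on a fully substituted cyclopentane would attack, through C7, the C8 carbonyl of a 1,3-dioxan-5-one unit that already holds O9 and O14. The product is the 6-oxodaucane A1, with an 8α tertiary hydroxyl, a 9α,14-acetonide, a 10α silyl ether and a 4β silyl ether.

- For it: C8 is created with its oxygen and with C14 attached, so no methylenation or late epoxidation is needed (the epoxide would come from the 8,14-diol by sulfonate displacement). The C9 and C10 oxygens are carried in from the chain and do not depend on face selectivity on a seven-membered ring. On the C8–C10 oxygenation it is stronger than the chosen route.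
- Against it: the cyclisation substrate must carry C1, C4, C5, C9 and C10 before the ring exists, which means a long linear sequence on a crowded cyclopentane. Seven-membered ring closure by aldol addition to a hindered, doubly α-oxygenated ketone is entropically poor and reversible. The Lewis acid also threatens the acetonide and the tertiary silyl ether. The C8 configuration depends on a transition state that cannot be predicted with confidence.
- Comparison: the chosen route gives up the built-in C8 oxygenation, but forms both rings and C1 in one catalytic, strain-driven and irreversible step from a chain that takes eight steps to make.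

**Alternative 2:** The cyclopentane is cut at C4–C5 and closed by a samarium-mediated Reformatsky reaction. One-electron reduction of a C5 α-bromo ester gives a samarium enolate that adds to a tethered isopropyl ketone, giving the cyclopentane A2 with the C4 carbinol, H5 and the C1 quaternary centre (methyl and propenyl) in the target's configuration.

- For it: a chelated, chair-like transition state sets the tertiary carbinol at C4 and the hydrogen at C5 together and relative to C1. On the C4/C5 relationship it is stronger than the chosen route, which leaves H5 to an enolate protonation and C4 to a face-selective organocerium addition.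
- Against it: the step only relays chirality. The C1 quaternary centre has to be made enantioselectively beforehand by a separate method, and the seven-membered ring is still entirely missing after the key step. It would have to be built from the ester and the propenyl group by chain extension and a separate ring closure. The bromo ester is also formed as a mixture of epimers.
- Comparison: the chosen route has weaker control of C4/C5, but its key step creates C1 and closes both rings, with the alkenes already placed where oxygen is needed.

**Alternative 3:** The bonds C1–C15 and C5–C6 are cut. A copper-catalysed asymmetric conjugate addition of a methylaluminium reagent (chiral phosphoramidite ligand) to the enone A4 would create the C1 quaternary centre, and the aluminium enolate would be trapped at C5 by the aldehyde A5, giving the aldol adduct A3.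

- For it: three centres (C1, C5, C6) come from one operation. The trans relationship between H5 and C15 is fixed by C–C bond formation anti to the larger β-substituent, and the C6 oxygen is in place. On H5/C6 it is clearly stronger than the chosen route.
- Against it: cyclopentenones are the least favourable ring size for quaternary-centre formation by this addition. Aldehyde A5 is an enolisable β,γ-unsaturated aldehyde that isomerises easily, and the carbinol configuration at C6 is not reliably controlled. A3 is a β-hydroxy ketone prone to retro-aldol cleavage. The seven-membered ring still has to be closed after a one-carbon homologation at C10.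
- Comparison: the chosen route needs no separate seven-membered ring closure and no C9 homologation. Its price is that H5 and C6 are set afterwards on the bicycle.

Key step: step 9

Assumption: Rh2(S-PTAD)4 is taken to select the alkene face that leads to (1R)-16; if the sense of induction is the opposite, Rh2(R-PTAD)4 is used and nothing else changes.

## Route

Step 1
Reactants: 1 acrolein; 2 ethyl 2-(triphenylphosphoranylidene)propanoate
Product: 3 ethyl (2E)-2-methylpenta-2,4-dienoate
Conditions: CH2Cl2, 0 °C → rt
Reagents that add atoms: none
Why: Wittig olefination with a stabilised ylide; such ylides give the E trisubstituted enoate, which places the vinyl group cis to the methyl group as the later cyclopropanation requires.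

Step 2
Reactants: 3 ethyl (2E)-2-methylpenta-2,4-dienoate
Product: 4 (2E)-2-methylpenta-2,4-dien-1-ol
Conditions: i-Bu2AlH (2.2 equiv), CH2Cl2, −78 → 0 °C
Reagents that add atoms: none
Why: 1,2-Reduction of a conjugated ester by an aluminium hydride; the diene is not touched and the alkene geometry is kept.

Step 3
Reactants: 4 (2E)-2-methylpenta-2,4-dien-1-ol
Product: 5 (3E)-5-bromo-4-methylpenta-1,3-diene
Conditions: PBr3 (0.4 equiv), Et2O, −10 → 0 °C; used crude
Reagents that add atoms: phosphorus tribromide, BrP(Br)Br
Why: Conversion of a primary allylic alcohol into the bromide through its phosphite ester; low temperature and the conjugation of the product diene favour the unrearranged primary bromide.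

Step 4
Reactants: 5 (3E)-5-bromo-4-methylpenta-1,3-diene; 6 diethyl malonate
Product: 7 diethyl 2-[(2E)-2-methylpenta-2,4-dien-1-yl]propanedioate
Conditions: NaH, 6 (1.5 equiv), THF, 0 °C → rt
Reagents that add atoms: none
Why: Malonic ester alkylation; the soft enolate displaces the primary allylic bromide directly (SN2), and excess malonate suppresses double alkylation.

Step 5
Reactants: 7 diethyl 2-[(2E)-2-methylpenta-2,4-dien-1-yl]propanedioate
Product: 9 (4E)-4-methylhepta-4,6-dienoic acid, via the dienylmalonic acid 8 (not isolated)
Conditions: KOH, EtOH/H2O, 80 °C; aq. HCl; then pyridine, 110 °C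
Reagents that add atoms: potassium hydroxide, [K+].[OH-]
Why: Saponification and thermal decarboxylation of the malonic acid; the diene carries a cis substituent at its terminus and is therefore a poor Diels–Alder diene, so it should survive the heating.

Step 6
Reactants: 9 (4E)-4-methylhepta-4,6-dienoic acid
Product: 11 (5E)-1-diazo-5-methylocta-5,7-dien-2-one, via the isobutyl carbonic mixed anhydride 10 (not isolated)
Conditions: i-BuOCOCl, Et3N, THF, −15 °C; then CH2N2, Et2O, 0 °C → rt
Reagents that add atoms: diazomethane, C=[N+]=[N-]
Why: Acylation of diazomethane by a mixed carbonic anhydride (first stage of the Arndt–Eistert sequence); no hydrogen chloride is set free, which protects the diene.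

Step 7
Reactants: 11 (5E)-1-diazo-5-methylocta-5,7-dien-2-one; 12 acetaldehyde
Product: 13 (7E)-3-diazo-2-hydroxy-7-methyldeca-7,9-dien-4-one (racemic at C2, which is lost in step 8)
Conditions: LiN(i-Pr)2, THF, −78 °C; then 12, −78 °C
Reagents that add atoms: none
Why: Aldol-type addition of a lithiated acyldiazomethane to an aldehyde; the diazo C–H is removed faster than the α′-methylene protons at −78 °C and the diazo group stays in place.

Step 8
Reactants: 13 (7E)-3-diazo-2-hydroxy-7-methyldeca-7,9-dien-4-one
Product: 14 (7E)-3-diazo-7-methyldeca-1,7,9-trien-4-one
Conditions: POCl3, Et3N, CH2Cl2, 0 °C; kept cold and used at once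
Reagents that add atoms: none
Why: Dehydration of a β-hydroxy-α-diazo ketone through its dichlorophosphate, the standard route to vinyldiazo carbonyl compounds; the product is used at once because vinyldiazo compounds with a free vinyl terminus slowly close to pyrazoles.

Step 9
Reactants: 14 (7E)-3-diazo-7-methyldeca-1,7,9-trien-4-one
Product: 16 (1R)-1-methylbicyclo[5.3.0]deca-5,9-dien-4-one (daucane numbering: C4 ketone, C5=C6, C9=C10), via the cis-divinylcyclopropane 15 (not isolated)
Conditions: Rh2(S-PTAD)4 (1 mol %), PhMe, −40 °C → rt, slow addition of 14; then 80 °C
Reagents that add atoms: none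
Why: The divalent rhodium carboxylate dimer Rh2(S-PTAD)4, dirhodium tetrakis[(S)-(1-adamantyl)(N-phthalimido)acetate], decomposes the diazo group of 14 to a vinyl/acyl (donor/acceptor) carbenoid at C5, which adds to the tethered C1=C10 alkene in an asynchronous but stereospecific cyclopropanation, C5–C1 forming first while the developing charge at C10 is stabilised by the C9=C8 vinyl group; the closest known reaction type is the intramolecular tandem cyclopropanation/Cope rearrangement of diene-tethered vinyldiazo compounds, a formal (4+3) cycloaddition. The five-membered ring closes in the cyclopropanation as a bicyclo[3.1.0]hexan-2-one (5-exo attack of C5 on C1, with C10 left outside that ring), and the seven-membered ring closes in the [3,3] shift of 15 through a boat transition state that forms C7–C8 and breaks C5–C10 with release of the cyclopropane strain. C1 is the only stereocentre that survives: it is set by the alkene face that the chiral carboxylate ligands expose to the carbenoid and is carried unchanged through the stereospecific Cope step, whereas the C5 and C10 centres of 15 become sp2. The step needs site selectivity for the proximal alkene, which the two-carbon tether secures because only five-ring closure is within reach; it needs the two vinyl groups cis, which follows from the tether forcing the C5 vinyl group onto the face of the C15 methyl and from the E alkene putting the C9 vinyl group on that same face; and it needs the carbenoid carbon to react in preference to C–H insertion or attack at the vinyl terminus, which the donor/acceptor carbenoid, the non-polar solvent and slow addition favour. A ketone acceptor is known to erode induction with the prolinate catalyst Rh2(S-DOSP)4 that is usual for vinyldiazoacetates, which is why the phthalimido catalyst is chosen. The C15 methyl is cis to both vinyl groups and crowds the boat, so the rearrangement may not finish at room temperature and the mixture is warmed to 80 °C before work-up.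

Step 10
Reactants: 16 (1R)-1-methylbicyclo[5.3.0]deca-5,9-dien-4-one
Product: 18 (1R,5S,6S)-6-hydroxy-1-methylbicyclo[5.3.0]dec-9-en-4-one (daucane numbering; 5α-H, 6α-OH, trans-fused), via the 6α-boryl ketone 17 (not isolated)
Conditions: CuCl (5 mol %), NaOt-Bu (10 mol %), DPEphos, B2pin2, MeOH (2 equiv), THF, rt; then NaBO3·4H2O, THF/H2O, rt
Reagents that add atoms: sodium perborate, [Na+].[O-]OB=O
Why: Copper-catalysed conjugate borylation of an enone followed by oxidation of the C–B bond with retention; the monovalent copper boryl should add to C6 on the α face, away from the C15 methyl, and methanol should protonate the copper enolate at C5 on that same face, as kinetic attack next to an angular methyl does in steroidal cyclopentanones, giving the trans ring fusion. The isolated C9=C10 alkene does not react with the copper boryl.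

Step 11
Reactants: 18 (1R,5S,6S)-6-hydroxy-1-methylbicyclo[5.3.0]dec-9-en-4-one
Product: 19 6α-(tert-butyldimethylsilyloxy)-1β-methyl-5αH-bicyclo[5.3.0]dec-9-en-4-one
Conditions: TBSOTf, 2,6-lutidine, CH2Cl2, −78 → 0 °C
Reagents that add atoms: tert-butyldimethylsilyl triflate, CC(C)(C)[Si](C)(C)OS(=O)(=O)C(F)(F)F
Why: Silylation of a hindered secondary alcohol under weakly basic conditions, so that the β-hydroxy ketone neither epimerises at C5 nor undergoes retro-aldol cleavage; the silyl ether prevents alkoxide formation in step 12.

Step 12
Reactants: 19 6α-(tert-butyldimethylsilyloxy)-1β-methyl-5αH-bicyclo[5.3.0]dec-9-en-4-one; 20 isopropylmagnesium chloride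
Product: 21 6α-(tert-butyldimethylsilyloxy)-14-nor-5αH-dauc-9-en-4β-ol (4α-isopropyl, 1β-methyl)
Conditions: CeCl3, THF, −78 → 0 °C
Reagents that add atoms: none
Why: Organocerium addition to a hindered, enolisable ketone; the weakly basic cerium reagent suppresses enolisation (which would expel the silyloxy group) and β-hydride reduction. Attack should come from the α face, because the β face of the cyclopentanone is screened by the cis-1,3 angular methyl, as in hydride additions to 15- and 16-oxo steroids, giving the 4β-hydroxyl.

Step 13
Reactants: 21 6α-(tert-butyldimethylsilyloxy)-14-nor-5αH-dauc-9-en-4β-ol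
Product: 22 6α-(tert-butyldimethylsilyloxy)-4β-hydroxy-14-nor-5αH-dauc-9-en-8-one
Conditions: Rh2(cap)4 (1 mol %; cap = caprolactamate), t-BuOOH (70 % aq., 5 equiv), K2CO3, CH2Cl2, rt
Reagents that add atoms: tert-butyl hydroperoxide, CC(C)(C)OO
Why: Allylic oxidation of a cycloalkene to the enone by tert-butylperoxyl radicals; C8 is the only allylic carbon bearing hydrogen, and the allyl radical should capture oxygen at C8, not at the neopentyl end C10.

Step 14
Reactants: 22 6α-(tert-butyldimethylsilyloxy)-4β-hydroxy-14-nor-5αH-dauc-9-en-8-one
Product: 23 6α-(tert-butyldimethylsilyloxy)-4β,9α,10α-trihydroxy-14-nor-5αH-daucan-8-one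
Conditions: OsO4 (5 mol %), NMO, citric acid, t-BuOH/H2O, rt
Reagents that add atoms: N-methylmorpholine N-oxide, C[N+]1([O-])CCOCC1; water, O
Why: Osmium-catalysed syn-dihydroxylation, with citric acid to keep turnover on an electron-poor alkene; both oxygens should enter from the α face, because C10 adjoins the quaternary C1 whose axial methyl blocks the β face, as in α-face additions to steroidal 1-en-3-ones.

Step 15
Reactants: 23 6α-(tert-butyldimethylsilyloxy)-4β,9α,10α-trihydroxy-14-nor-5αH-daucan-8-one
Product: 24 6α-(tert-butyldimethylsilyloxy)-4β-hydroxy-9α,10α-(isopropylidenedioxy)-14-nor-5αH-daucan-8-one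
Conditions: 2,2-dimethoxypropane, PPTS (cat.), acetone, rt
Reagents that add atoms: 2,2-dimethoxypropane, COC(C)(C)OC
Why: Acetonide formation on a cis-1,2-diol by acetal exchange; the tertiary alcohol does not form a stable acetal, and the mild acid leaves the silyl ether and the α-hydroxy ketone intact.

Step 16
Reactants: 24 6α-(tert-butyldimethylsilyloxy)-4β-hydroxy-9α,10α-(isopropylidenedioxy)-14-nor-5αH-daucan-8-one
Product: 25 6α-(tert-butyldimethylsilyloxy)-9α,10α-(isopropylidenedioxy)-5αH-dauc-8(14)-en-4β-ol
Conditions: Cp2TiMe2 (3 equiv), PhMe, 65 °C, dark
Reagents that add atoms: dimethyltitanocene, C[Ti+2]C.[cH-]1cccc1.[cH-]1cccc1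
Why: Petasis methylenation; the titanium methylidene is not basic, so the α-alkoxy ketone neither epimerises at C9 nor eliminates the C10 oxygen, and the excess allows for reagent consumed by the tertiary hydroxyl.

Step 17
Reactants: 25 6α-(tert-butyldimethylsilyloxy)-9α,10α-(isopropylidenedioxy)-5αH-dauc-8(14)-en-4β-ol
Product: 26 9α,10α-(isopropylidenedioxy)-5αH-dauc-8(14)-ene-4β,6α-diol
Conditions: Bu4NF, THF, rt
Reagents that add atoms: none
Why: Fluoride cleavage of the silyl ether; the acetonide, the alkene and the tertiary alcohol are inert to fluoride.

Step 18
Reactants: 26 9α,10α-(isopropylidenedioxy)-5αH-dauc-8(14)-ene-4β,6α-diol; 27 3-methylbutanoyl chloride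
Product: 28 4β-hydroxy-9α,10α-(isopropylidenedioxy)-5αH-dauc-8(14)-en-6α-yl 3-methylbutanoate
Conditions: pyridine, DMAP (cat.), CH2Cl2, 0 °C → rt
Reagents that add atoms: none
Why: DMAP-catalysed acylation; of the two free hydroxyls only the secondary one at C6 reacts, since the tertiary C4 hydroxyl flanked by isopropyl and the ring fusion is not acylated under these conditions.

Step 19
Reactants: 28 4β-hydroxy-9α,10α-(isopropylidenedioxy)-5αH-dauc-8(14)-en-6α-yl 3-methylbutanoate
Product: 29 4β,9α,10α-trihydroxy-5αH-dauc-8(14)-en-6α-yl 3-methylbutanoate
Conditions: AcOH/H2O (4:1), 40 °C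
Reagents that add atoms: none
Why: Mild acid hydrolysis of the acetonide, which proceeds at the acetal carbon and not by ionisation of the allylic C9–O bond; the ester and the tertiary alcohol should tolerate dilute acetic acid.

Step 20
Reactants: 29 4β,9α,10α-trihydroxy-5αH-dauc-8(14)-en-6α-yl 3-methylbutanoate
Product: 30 (1S,4R,5S,6S,8S,9S,10S)-8α,14-epoxy-4β,9α,10α-trihydroxy-5αH-daucan-6α-yl 3-methylbutanoate (target)
Conditions: VO(acac)2 (5 mol %), t-BuOOH (in decane, 1.5 equiv), CH2Cl2, 0 °C → rt
Reagents that add atoms: tert-butyl hydroperoxide, CC(C)(C)OO
Why: Vanadium-catalysed, hydroxyl-directed epoxidation of an allylic alcohol; the vanadate ester of the 9α-hydroxyl (supported by the homoallylic 10α-hydroxyl on the same face) delivers the peroxide oxygen to the α face of C8=C14, so the epoxide oxygen ends cis to 9-OH and C14 lies β. Nothing follows this step, so the epoxide meets neither acid nor base.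

## Compound list

1 | acrolein (prop-2-enal) | C=CC=O | starting material
2 | ethyl 2-(triphenylphosphoranylidene)propanoate | CCOC(=O)C(C)=P(c1ccccc1)(c1ccccc1)c1ccccc1 | starting material
3 | ethyl (2E)-2-methylpenta-2,4-dienoate | C=C/C=C(\C)C(=O)OCC | intermediate
4 | (2E)-2-methylpenta-2,4-dien-1-ol | C=C/C=C(\C)CO | intermediate
5 | (3E)-5-bromo-4-methylpenta-1,3-diene | C=C/C=C(\C)CBr | intermediate
6 | diethyl malonate | CCOC(=O)CC(=O)OCC | starting material
7 | diethyl 2-[(2E)-2-methylpenta-2,4-dien-1-yl]propanedioate | C=C/C=C(\C)CC(C(=O)OCC)C(=O)OCC | intermediate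
8 | 2-[(2E)-2-methylpenta-2,4-dien-1-yl]propanedioic acid | C=C/C=C(\C)CC(C(=O)O)C(=O)O | intermediate (not isolated)
9 | (4E)-4-methylhepta-4,6-dienoic acid | C=C/C=C(\C)CCC(=O)O | intermediate
10 | (4E)-4-methylhepta-4,6-dienoic isobutyl carbonic anhydride | C=C/C=C(\C)CCC(=O)OC(=O)OCC(C)C | intermediate (not isolated)
11 | (5E)-1-diazo-5-methylocta-5,7-dien-2-one | C=C/C=C(\C)CCC(=O)C=[N+]=[N-] | intermediate
12 | acetaldehyde | CC=O | starting material
13 | (7E)-3-diazo-2-hydroxy-7-methyldeca-7,9-dien-4-one (racemic at C2) | C=C/C=C(\C)CCC(=O)C(=[N+]=[N-])C(C)O | intermediate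
14 | (7E)-3-diazo-7-methyldeca-1,7,9-trien-4-one | C=C/C=C(\C)CCC(=O)C(=[N+]=[N-])C=C | intermediate
15 | (1S,5R,6R)-1,6-diethenyl-5-methylbicyclo[3.1.0]hexan-2-one (both vinyl groups and the methyl on one face) | C=C[C@@]12C(=O)CC[C@]1(C)[C@H]2C=C | intermediate (not isolated)
16 | (1R)-1-methylbicyclo[5.3.0]deca-5,9-dien-4-one, daucane numbering [(3aR)-3a-methyl-3,3a,6,7-tetrahydroazulen-1(2H)-one] | O=C1CC[C@]2(C)C=CCCC=C12 | intermediate
17 | 6α-(4,4,5,5-tetramethyl-1,3,2-dioxaborolan-2-yl)-1β-methyl-5αH-bicyclo[5.3.0]dec-9-en-4-one | CC1(C)OB(OC1(C)C)[C@H]1CCC=C[C@@]2(C)CCC(=O)[C@H]12 | intermediate (not isolated)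
18 | (1R,5S,6S)-6-hydroxy-1-methylbicyclo[5.3.0]dec-9-en-4-one (5α-H, 6α-OH) | O[C@H]1CCC=C[C@@]2(C)CCC(=O)[C@H]12 | intermediate
19 | 6α-(tert-butyldimethylsilyloxy)-1β-methyl-5αH-bicyclo[5.3.0]dec-9-en-4-one | CC(C)(C)[Si](C)(C)O[C@H]1CCC=C[C@@]2(C)CCC(=O)[C@H]12 | intermediate
20 | isopropylmagnesium chloride | CC(C)[Mg]Cl | starting material
21 | 6α-(tert-butyldimethylsilyloxy)-14-nor-5αH-dauc-9-en-4β-ol | CC(C)(C)[Si](C)(C)O[C@H]1CCC=C[C@@]2(C)CC[C@@](O)(C(C)C)[C@H]12 | intermediate
22 | 6α-(tert-butyldimethylsilyloxy)-4β-hydroxy-14-nor-5αH-dauc-9-en-8-one | CC(C)(C)[Si](C)(C)O[C@H]1CC(=O)C=C[C@@]2(C)CC[C@@](O)(C(C)C)[C@H]12 | intermediate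
23 | 6α-(tert-butyldimethylsilyloxy)-4β,9α,10α-trihydroxy-14-nor-5αH-daucan-8-one | CC(C)(C)[Si](C)(C)O[C@H]1CC(=O)[C@@H](O)[C@@H](O)[C@@]2(C)CC[C@@](O)(C(C)C)[C@H]12 | intermediate
24 | 6α-(tert-butyldimethylsilyloxy)-4β-hydroxy-9α,10α-(isopropylidenedioxy)-14-nor-5αH-daucan-8-one | CC(C)(C)[Si](C)(C)O[C@H]1CC(=O)[C@@H](OC3(C)C)[C@@H](O3)[C@@]2(C)CC[C@@](O)(C(C)C)[C@H]12 | intermediate
25 | 6α-(tert-butyldimethylsilyloxy)-9α,10α-(isopropylidenedioxy)-5αH-dauc-8(14)-en-4β-ol | CC(C)(C)[Si](C)(C)O[C@H]1CC(=C)[C@@H](OC3(C)C)[C@@H](O3)[C@@]2(C)CC[C@@](O)(C(C)C)[C@H]12 | intermediate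
26 | 9α,10α-(isopropylidenedioxy)-5αH-dauc-8(14)-ene-4β,6α-diol | O[C@H]1CC(=C)[C@@H](OC3(C)C)[C@@H](O3)[C@@]2(C)CC[C@@](O)(C(C)C)[C@H]12 | intermediate
27 | 3-methylbutanoyl chloride | CC(C)CC(Cl)=O | starting material
28 | 4β-hydroxy-9α,10α-(isopropylidenedioxy)-5αH-dauc-8(14)-en-6α-yl 3-methylbutanoate | CC(C)CC(=O)O[C@H]1CC(=C)[C@@H](OC3(C)C)[C@@H](O3)[C@@]2(C)CC[C@@](O)(C(C)C)[C@H]12 | intermediate
29 | 4β,9α,10α-trihydroxy-5αH-dauc-8(14)-en-6α-yl 3-methylbutanoate | CC(C)CC(=O)O[C@H]1CC(=C)[C@@H](O)[C@@H](O)[C@@]2(C)CC[C@@](O)(C(C)C)[C@H]12 | intermediate
30 | (1S,4R,5S,6S,8S,9S,10S)-8α,14-epoxy-4β,9α,10α-trihydroxy-5αH-daucan-6α-yl 3-methylbutanoate (CNP0307265.1) | CC(C)CC(=O)O[C@H]1C[C@]2(CO2)[C@@H](O)[C@@H](O)[C@@]2(C)CC[C@@](O)(C(C)C)[C@H]12 | target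

## Step count and least certain steps

Total: 20 steps. Longest linear sequence: 20 steps, from acrolein 1 to 30; the route is fully linear.

**Step 9 (key step).**
- Most likely failure: poor discrimination between the two faces of the C1=C10 alkene. The acceptor group is a ketone, not an ester, and the alkene is trisubstituted; both are known to lower induction by chiral dirhodium carboxylates.
- Second concern: a sluggish Cope rearrangement, because the C15 methyl is cis to both vinyl groups and crowds the boat transition state. The warming stage is included for this reason. Above about 130 °C a homo-1,5-hydrogen shift from the methyl group would begin to compete.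
- Further concern: ring closure of 14 to a pyrazole before the catalyst acts.
- Fallback: setting out from 14, the cyclisation is run with achiral Rh2(OAc)4 in CH2Cl2 and warmed as before, which should give racemic 1-methylbicyclo[5.3.0]deca-5,9-dien-4-one F1. The conditions of step 10 then give, besides 17 and 18, the enantiomeric boryl ketone 6β-(pinacolatoboryl)-1α-methyl-5βH-bicyclo[5.3.0]dec-9-en-4-one F2 (not isolated) and the enantiomeric alcohol (1S,5R,6R)-6-hydroxy-1-methylbicyclo[5.3.0]dec-9-en-4-one F3. Acylation of this racemate with vinyl acetate and immobilised Candida antarctica lipase B should, by Kazlauskas' rule, esterify the (6R)-alcohol F3 to (1S,5R,6R)-6-acetoxy-1-methylbicyclo[5.3.0]dec-9-en-4-one F4 and leave 18 unreacted. After chromatographic separation the route is rejoined at 18. Asymmetric catalysis is thus replaced by a kinetic resolution.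

**Step 10.**
- Most likely failure: protonation of the copper enolate at C5 from the β face, giving the cis-fused ketone. The cis fusion is probably the more stable one for a cyclopentanone, and the boryl group on C6 may shield the α face.
- Second concern: low face selectivity of the boryl addition at C6, since the C15 methyl and C10 flank the enone plane on opposite sides. A chiral bisphosphine on copper can override this, but it does not address the protonation.
- The configuration has to be checked at 18, because C5 can no longer be corrected after step 12.
- Fallback: setting out from 16, nucleophilic epoxidation with alkaline hydrogen peroxide (H2O2, NaOH, MeOH, 0 °C) should give 5α,6α-epoxy-1β-methylbicyclo[5.3.0]dec-9-en-4-one F5. Reduction with SmI2 in THF/MeOH at −78 °C cleaves the C5–O bond and leaves the C6 oxygen. The samarium enolate, chelated to the C6 alkoxide, is protonated at C5 in a geometry different from that of the boryl enolate, and the route is rejoined at 18.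

**Step 12.**
- Most likely failure: enolisation of the hindered ketone with loss of the silyloxy group (back to the enone), hydride transfer from the isopropyl reagent, or addition from the β face.
- Fallback: setting out from 19, isopropenylmagnesium bromide with CeCl3 is used. This nucleophile is smaller and cannot donate a β-hydride, and should give 6α-(tert-butyldimethylsilyloxy)-4α-(prop-1-en-2-yl)-1β-methyl-5αH-bicyclo[5.3.0]dec-9-en-4β-ol F6. Hydrogen-atom-transfer hydrogenation (Mn(dpm)3, PhSiH3, t-BuOOH, i-PrOH) reduces the 1,1-disubstituted alkene in preference to the 1,2-disubstituted ring alkene and leads back to 21.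

**Step 13.**
- Most likely failure: oxygen capture at C10 by the allyl radical (giving the transposed enone), low conversion, or over-oxidation.
- Fallback: setting out from 21, SeO2 (cat.) with t-BuOOH in CH2Cl2 hydroxylates C8 through an ene reaction and [2,3] shift, a sequence that can only end at C8. It gives 6α-(tert-butyldimethylsilyloxy)-14-nor-5αH-dauc-9-ene-4β,8-diol F7 as a mixture of C8 epimers. MnO2 in CH2Cl2 then oxidises the allylic alcohol, and both epimers converge on 22.

## Further compounds

F1 | step 9 | racemic 1-methylbicyclo[5.3.0]deca-5,9-dien-4-one | O=C1CCC2(C)C=CCCC=C12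
F2 | step 9 | 6β-(pinacolatoboryl)-1α-methyl-5βH-bicyclo[5.3.0]dec-9-en-4-one (enantiomer of 17) | CC1(C)OB(OC1(C)C)[C@@H]1CCC=C[C@]2(C)CCC(=O)[C@@H]12
F3 | step 9 | (1S,5R,6R)-6-hydroxy-1-methylbicyclo[5.3.0]dec-9-en-4-one (enantiomer of 18) | O[C@@H]1CCC=C[C@]2(C)CCC(=O)[C@@H]12
F4 | step 9 | (1S,5R,6R)-6-acetoxy-1-methylbicyclo[5.3.0]dec-9-en-4-one | CC(=O)O[C@@H]1CCC=C[C@]2(C)CCC(=O)[C@@H]12
F5 | step 10 | 5α,6α-epoxy-1β-methylbicyclo[5.3.0]dec-9-en-4-one | O3[C@H]1CCC=C[C@@]2(C)CCC(=O)[C@]123
F6 | step 12 | 6α-(tert-butyldimethylsilyloxy)-4α-(prop-1-en-2-yl)-1β-methyl-5αH-bicyclo[5.3.0]dec-9-en-4β-ol | CC(C)(C)[Si](C)(C)O[C@H]1CCC=C[C@@]2(C)CC[C@@](O)(C(C)=C)[C@H]12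
F7 | step 13 | 6α-(tert-butyldimethylsilyloxy)-14-nor-5αH-dauc-9-ene-4β,8-diol (C8 epimers) | CC(C)(C)[Si](C)(C)O[C@H]1CC(O)C=C[C@@]2(C)CC[C@@](O)(C(C)C)[C@H]12
A1 | alternative 1 | 6-oxodaucane with 8α-hydroxyl, 9α,14-acetonide, 10α-(tert-butyldimethylsilyloxy) and 4β-(triethylsilyloxy) groups | O=C1C[C@]2(O)COC(C)(C)O[C@H]2[C@@H](O[Si](C)(C)C(C)(C)C)[C@@]3(C)CC[C@@](O[Si](CC)(CC)CC)(C(C)C)[C@H]13
A2 | alternative 2 | ethyl 2-hydroxy-2-isopropyl-5-methyl-5-[(E)-prop-1-enyl]cyclopentane-1-carboxylate | CCOC(=O)[C@H]1[C@](O)(C(C)C)CC[C@]1(C)/C=C/C
A3 | alternative 3 | 2-(1-hydroxy-3-iodobut-3-enyl)-3-methyl-3-[(tert-butyldimethylsilyloxy)methyl]cyclopentan-1-one | C=C(I)C[C@H](O)[C@H]1C(=O)CC[C@]1(C)CO[Si](C)(C)C(C)(C)C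
A4 | alternative 3 | 3-[(tert-butyldimethylsilyloxy)methyl]cyclopent-2-en-1-one | O=C1CCC(CO[Si](C)(C)C(C)(C)C)=C1
A5 | alternative 3 | 3-iodobut-3-enal | C=C(I)CC=O
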